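**Retrosynthetic overview**

1. Target 17 ← MOM ether 16 ← resorcylate 13 + prenal 14: the pyran ring is closed last (C4–C4a and O1–C2) on the only free ortho C–H/OH pair.
2. 13 ← C-prenyl dione 10 by dehydrogenation through selenide 11; 10 ← dione 8 + prenyl bromide 9, alkylated at the carbon between the two carbonyls.
3. 8 ← enone 5 + dimethyl malonate 6. The feature used is the fully substituted benzene ring (chromene C4a, C5, C6, C7, C8, C8a): it is a resorcylate with oxygens on C7 and C8a flanking C8 and the ester on C6, so C8 is C2 of a cyclohexane-1,3-dione made by Michael addition (C5–C6) and Claisen closure (C7–C8).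
4. 5 ← methyl 3-(4-hydroxyphenyl)propanoate 1 by MOM protection, partial reduction and Wittig olefination with ylide 4.
5. Ring order: phenol ring purchased; central carbocycle built in step 4 and aromatised in step 7; pyran ring in step 8.

Key step: step 4

Assumption: 7, 8 and 10 are racemic, and 8 and 10 exist largely as enols but are drawn as triketo tautomers; 11 and 12 are racemic and drawn as one enantiomer with the relative configuration shown.

**Route**

Step 1
Reactants: 1 methyl 3-(4-hydroxyphenyl)propanoate
Product: 2 methyl 3-[4-(methoxymethoxy)phenyl]propanoate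
Conditions: MOMCl, i-Pr2NEt, CH2Cl2, 0 °C → rt
Reagents that add atoms: chloromethyl methyl ether, COCCl
Why: O-alkylation of the phenol by the reactive α-chloro ether under amine base (MOM protection) leaves the ester untouched and gives an acetal that survives hydride, ylide, alkoxide and amide bases.

Step 2
Reactants: 2 methyl 3-[4-(methoxymethoxy)phenyl]propanoate
Product: 3 3-[4-(methoxymethoxy)phenyl]propanal
Conditions: i-Bu2AlH (1.05 equiv), CH2Cl2, −78 °C; MeOH, then aq potassium sodium tartrate
Reagents that add atoms: none
Why: Partial ester reduction with i-Bu2AlH at −78 °C should stop at the tetrahedral aluminium hemiacetal, which releases the aldehyde only on work-up.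

Step 3
Reactants: 3 3-[4-(methoxymethoxy)phenyl]propanal; 4 1-(triphenylphosphoranylidene)propan-2-one
Product: 5 (E)-6-[4-(methoxymethoxy)phenyl]hex-3-en-2-one
Conditions: CH2Cl2, rt → 40 °C
Reagents that add atoms: none
Why: Wittig olefination with a stabilised acyl ylide needs no added base (no aldol self-condensation) and should give the E-enone; the alkene geometry is in any case lost in step 4.

Step 4
Reactants: 5 (E)-6-[4-(methoxymethoxy)phenyl]hex-3-en-2-one; 6 dimethyl malonate
Product: 8 methyl 2,4-dioxo-6-{2-[4-(methoxymethoxy)phenyl]ethyl}cyclohexane-1-carboxylate, via Michael adduct 7 (not isolated)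
Conditions: NaOMe (1.2 equiv), MeOH, rt then reflux; cold 1 M HCl to pH 3
Reagents that add atoms: none
Why: Methoxide generates the malonate anion, which adds 1,4 to the enone at the carbon bearing the arylethyl chain (future chromene C5–C6 bond) to give 7 as its enolate; proton exchange in methanol makes the methyl-side enolate available, and this carbon acylates on one malonate ester carbonyl (future C7–C8 bond) with loss of methoxide. The closest known reaction type is the classical malonate Michael–Claisen synthesis of 5-substituted cyclohexane-1,3-dione-4-carboxylates (dihydroresorcylates) from alkylidene acetones. The ring closes in the 6-(enolendo)-exo-trig mode, because both enolate carbons lie in the new ring while the ester C=O is exocyclic to it, and closure is pulled to completion by deprotonation of the product to the delocalised trione anion. The one lasting new stereocenter (ring C6, bearing the arylethyl chain) forms without control since neither partner is chiral, so 8 is racemic and the centre is erased on aromatisation in step 7; the ester-bearing C1 is epimerisable. The step needs 1,4- over 1,2-addition and closure from the methyl side: the soft, reversibly adding malonate secures the first, and the second is the only productive course because the internal enolate could close only a four-membered ring.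

Step 5
Reactants: 8 methyl 2,4-dioxo-6-{2-[4-(methoxymethoxy)phenyl]ethyl}cyclohexane-1-carboxylate; 9 prenyl bromide (1-bromo-3-methylbut-2-ene)
Product: 10 methyl 6-{2-[4-(methoxymethoxy)phenyl]ethyl}-3-(3-methylbut-2-en-1-yl)-2,4-dioxocyclohexane-1-carboxylate
Conditions: KOH (1.0 equiv), H2O, 0 °C; then 9, 0 °C → rt
Reagents that add atoms: none
Why: One equivalent of base ionises only the vinylogous-acid dione (not the β-keto ester C1–H), and in water the hydrogen-bonded enolate oxygens are shielded, so the soft allylic bromide should alkylate the inter-carbonyl carbon (Stetter-type C-alkylation of cyclohexane-1,3-diones).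

Step 6
Reactants: 10 methyl 6-{2-[4-(methoxymethoxy)phenyl]ethyl}-3-(3-methylbut-2-en-1-yl)-2,4-dioxocyclohexane-1-carboxylate
Product: 11 methyl 4-hydroxy-6-{2-[4-(methoxymethoxy)phenyl]ethyl}-3-(3-methylbut-2-en-1-yl)-2-oxo-1-(phenylselanyl)cyclohex-3-ene-1-carboxylate (racemic, PhSe trans to the arylethyl chain)
Conditions: LiN(i-Pr)2 (2.2 equiv), THF, −78 → 0 °C; PhSeBr (1.1 equiv), −78 °C; cold 1 M HCl to pH 3–4
Reagents that add atoms: benzeneselenenyl bromide, Br[Se]c1ccccc1
Why: The second equivalent of amide removes the ester α-hydrogen at C1 from the dione monoanion, and this last-formed, most basic carbanion captures electrophilic selenium (selenenylation of an enolate dianion, analogous to γ-functionalisation of β-dicarbonyl dianions); PhSeBr should approach anti to the neighbouring arylethyl chain, which places selenium cis to C6–H at the new quaternary centre, and selenenylation at C5 instead would lead to the same arene in step 7.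

Step 7
Reactants: 11 methyl 4-hydroxy-6-{2-[4-(methoxymethoxy)phenyl]ethyl}-3-(3-methylbut-2-en-1-yl)-2-oxo-1-(phenylselanyl)cyclohex-3-ene-1-carboxylate
Product: 13 methyl 2,4-dihydroxy-6-{2-[4-(methoxymethoxy)phenyl]ethyl}-3-(3-methylbut-2-en-1-yl)benzoate, via selenoxide 12 (not isolated)
Conditions: mCPBA (1.0 equiv), CH2Cl2, −78 °C; then i-Pr2NH (2 equiv), −78 °C → rt
Reagents that add atoms: none
Why: Selenium is oxidised far faster than the prenyl olefin at −78 °C, and selenoxide 12 should undergo syn-elimination with the only β-hydrogen (the cis C6–H) on warming; the resulting cyclohexenedione tautomerises irreversibly to the resorcylate, while the amine holds the benzeneselenenic acid reversibly as a selenenamide, away from the prenyl group, until work-up.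

Step 8
Reactants: 13 methyl 2,4-dihydroxy-6-{2-[4-(methoxymethoxy)phenyl]ethyl}-3-(3-methylbut-2-en-1-yl)benzoate; 14 3-methylbut-2-enal (prenal)
Product: 16 methyl 7-hydroxy-5-{2-[4-(methoxymethoxy)phenyl]ethyl}-2,2-dimethyl-8-(3-methylbut-2-en-1-yl)-2H-chromene-6-carboxylate, via ortho-quinone methide 15 (not isolated)
Conditions: ethylenediammonium diacetate (0.2 equiv), toluene, reflux
Reagents that add atoms: none
Why: Iminium-activated prenal condenses at C5 of the benzoate, the only unsubstituted ring carbon (ortho to the 4-OH, para to the 2-OH), and loss of water gives 1-oxatriene 15, which closes by oxa-6π electrocyclisation (formal [3+3] chromene annulation of resorcinols with enals); the chelated 2-OH cannot take part because both its ortho carbons are substituted.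

Step 9
Reactants: 16 methyl 7-hydroxy-5-{2-[4-(methoxymethoxy)phenyl]ethyl}-2,2-dimethyl-8-(3-methylbut-2-en-1-yl)-2H-chromene-6-carboxylate
Product: 17 methyl 7-hydroxy-5-[2-(4-hydroxyphenyl)ethyl]-2,2-dimethyl-8-(3-methylbut-2-en-1-yl)-2H-chromene-6-carboxylate
Conditions: 3 M aq HCl, MeOH, rt → 40 °C
Reagents that add atoms: none
Why: Acid-catalysed acetal methanolysis removes the aryl MOM ether under conditions milder than those needed to protonate the prenyl or chromene double bonds; the ester-chelated 7-OH is a poor nucleophile, which should suppress chroman formation.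

**Compound list**

1 | methyl 3-(4-hydroxyphenyl)propanoate | COC(=O)CCc1ccc(O)cc1 | starting material
2 | methyl 3-[4-(methoxymethoxy)phenyl]propanoate | COCOc1ccc(CCC(=O)OC)cc1 | intermediate
3 | 3-[4-(methoxymethoxy)phenyl]propanal | COCOc1ccc(CCC=O)cc1 | intermediate
4 | 1-(triphenylphosphoranylidene)propan-2-one | CC(=O)C=P(c1ccccc1)(c1ccccc1)c1ccccc1 | starting material
5 | (E)-6-[4-(methoxymethoxy)phenyl]hex-3-en-2-one | CC(=O)/C=C/CCc1ccc(OCOC)cc1 | intermediate
6 | dimethyl malonate | COC(=O)CC(=O)OC | starting material
7 | dimethyl 2-{1-[4-(methoxymethoxy)phenyl]-5-oxohexan-3-yl}propanedioate (racemic Michael adduct, not isolated) | COC(=O)C(C(=O)OC)C(CC(C)=O)CCc1ccc(OCOC)cc1 | intermediate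
8 | methyl 2,4-dioxo-6-{2-[4-(methoxymethoxy)phenyl]ethyl}cyclohexane-1-carboxylate (racemic; enolised) | COC(=O)C1C(=O)CC(=O)CC1CCc1ccc(OCOC)cc1 | intermediate
9 | prenyl bromide (1-bromo-3-methylbut-2-ene) | CC(C)=CCBr | starting material
10 | methyl 6-{2-[4-(methoxymethoxy)phenyl]ethyl}-3-(3-methylbut-2-en-1-yl)-2,4-dioxocyclohexane-1-carboxylate (racemic; enolised) | COC(=O)C1C(=O)C(CC=C(C)C)C(=O)CC1CCc1ccc(OCOC)cc1 | intermediate
11 | methyl 4-hydroxy-6-{2-[4-(methoxymethoxy)phenyl]ethyl}-3-(3-methylbut-2-en-1-yl)-2-oxo-1-(phenylselanyl)cyclohex-3-ene-1-carboxylate (racemic; PhSe trans to the arylethyl chain) | COC(=O)[C@]1([Se]c2ccccc2)C(=O)C(CC=C(C)C)=C(O)C[C@@H]1CCc1ccc(OCOC)cc1 | intermediate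
12 | methyl 1-(benzeneseleninyl)-4-hydroxy-6-{2-[4-(methoxymethoxy)phenyl]ethyl}-3-(3-methylbut-2-en-1-yl)-2-oxocyclohex-3-ene-1-carboxylate (selenoxide, not isolated; mixture at selenium) | COC(=O)[C@]1([Se](=O)c2ccccc2)C(=O)C(CC=C(C)C)=C(O)C[C@@H]1CCc1ccc(OCOC)cc1 | intermediate
13 | methyl 2,4-dihydroxy-6-{2-[4-(methoxymethoxy)phenyl]ethyl}-3-(3-methylbut-2-en-1-yl)benzoate | COC(=O)c1c(O)c(CC=C(C)C)c(O)cc1CCc1ccc(OCOC)cc1 | intermediate
14 | 3-methylbut-2-enal (prenal) | CC(C)=CC=O | starting material
15 | methyl 2-hydroxy-6-{2-[4-(methoxymethoxy)phenyl]ethyl}-3-(3-methylbut-2-en-1-yl)-5-(3-methylbut-2-en-1-ylidene)-4-oxocyclohexa-1(6),2-diene-1-carboxylate (ortho-quinone methide, not isolated; side-chain alkene cis to the ring carbonyl) | CC(C)=C/C=C1\C(=O)C(CC=C(C)C)=C(O)C(C(=O)OC)=C1CCc1ccc(OCOC)cc1 | intermediate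
16 | methyl 7-hydroxy-5-{2-[4-(methoxymethoxy)phenyl]ethyl}-2,2-dimethyl-8-(3-methylbut-2-en-1-yl)-2H-chromene-6-carboxylate | COC(=O)c1c(O)c(CC=C(C)C)c2c(c1CCc1ccc(OCOC)cc1)C=CC(C)(C)O2 | intermediate
17 | methyl 7-hydroxy-5-[2-(4-hydroxyphenyl)ethyl]-2,2-dimethyl-8-(3-methylbut-2-en-1-yl)-2H-chromene-6-carboxylate | COC(=O)c1c(O)c(CC=C(C)C)c2c(c1CCc1ccc(O)cc1)C=CC(C)(C)O2 | target

**Step count and risks**

Total step count: 9. Longest linear sequence: 9 steps (from 1).

Steps most likely to fail:

1. Step 6 (with its follow-up, step 7). Electrophilic selenium may add to the prenyl double bond or attack the inter-carbonyl carbon instead of a carbon flanking C6. The selenoxide may also lack a syn β-hydrogen if selenium enters cis to the arylethyl chain, and then decompose by other paths. Fallback, setting out from 10: exhaustive O-silylation with TBSOTf and Et3N in CH2Cl2 should give the cyclohexa-1,3-diene methyl 2,4-bis[(tert-butyldimethylsilyl)oxy]-6-{2-[4-(methoxymethoxy)phenyl]ethyl}-3-(3-methylbut-2-en-1-yl)cyclohexa-1,3-diene-1-carboxylate F1 (regioisomeric dienol ethers would converge). DDQ (1 equiv, CH2Cl2, 0 °C) should dehydrogenate it by hydride abstraction from C6, giving a cation stabilised by both silyloxy groups, followed by proton loss. This gives methyl 2,4-bis[(tert-butyldimethylsilyl)oxy]-6-{2-[4-(methoxymethoxy)phenyl]ethyl}-3-(3-methylbut-2-en-1-yl)benzoate F2; with both phenols capped, oxidative cyclisation of an ortho-prenyl phenol by the quinone is blocked. Bu4NF with AcOH in THF then removes the silyl groups and the route is rejoined at 13.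

2. Step 5. The ambident dione anion may alkylate on oxygen or take up a second prenyl group at the same carbon, and prenyl bromide may be lost to hydrolysis in water. Fallback, setting out from 8: Tsuji–Trost prenylation with methyl 3-methylbut-2-en-1-yl carbonate (COC(=O)OCC=C(C)C) and catalytic Pd(PPh3)4 (zerovalent palladium) in THF at rt without added base. The methoxide released on ionisation deprotonates the dione, which attacks the less hindered terminus of the π-prenyl complex. Any O-prenyl enol ether is itself an allylic electrophile and is re-ionised, so material should funnel to the C-prenyl compound. The route is rejoined directly at 10 with no new intermediate.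

3. Step 8. Condensation at C5 is slowed by the flanking arylethyl chain and by the electron-poor resorcylate, so self-condensation of prenal may outrun annulation. Fallback, setting out from 13: selective O-alkylation of the non-chelated 4-OH with 3-chloro-3-methylbut-1-yne (DBU, catalytic CuCl2, MeCN, 0 °C) should give methyl 2-hydroxy-6-{2-[4-(methoxymethoxy)phenyl]ethyl}-3-(3-methylbut-2-en-1-yl)-4-[(2-methylbut-3-yn-2-yl)oxy]benzoate F3. Heating F3 in N,N-diethylaniline at about 180 °C should trigger aryl propargyl Claisen rearrangement to C5, the only free ortho carbon (migration to the prenyl-bearing carbon is reversible), then 1,5-hydrogen shift and oxa-6π ring closure. The route is rejoined at 16.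

**Further compounds**

F1 | step 6 | methyl 2,4-bis[(tert-butyldimethylsilyl)oxy]-6-{2-[4-(methoxymethoxy)phenyl]ethyl}-3-(3-methylbut-2-en-1-yl)cyclohexa-1,3-diene-1-carboxylate (racemic) | COC(=O)C1=C(O[Si](C)(C)C(C)(C)C)C(CC=C(C)C)=C(O[Si](C)(C)C(C)(C)C)CC1CCc1ccc(OCOC)cc1
F2 | step 6 | methyl 2,4-bis[(tert-butyldimethylsilyl)oxy]-6-{2-[4-(methoxymethoxy)phenyl]ethyl}-3-(3-methylbut-2-en-1-yl)benzoate | COC(=O)c1c(O[Si](C)(C)C(C)(C)C)c(CC=C(C)C)c(O[Si](C)(C)C(C)(C)C)cc1CCc1ccc(OCOC)cc1
F0 | step 5 | none | none
F3 | step 8 | methyl 2-hydroxy-6-{2-[4-(methoxymethoxy)phenyl]ethyl}-3-(3-methylbut-2-en-1-yl)-4-[(2-methylbut-3-yn-2-yl)oxy]benzoate | COC(=O)c1c(O)c(CC=C(C)C)c(OC(C)(C)C#C)cc1CCc1ccc(OCOC)cc1
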